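A direct plan would cyanoethylate a butane-1,4-diamine core on both nitrogens to dinitrile A1, cap the inner nitrogens as tert-butyl carbamates, hydrogenate the nitriles to the diprotected tetraamine A2, and acylate its two primary amines with the cinnamoyl active ester A3, itself made by O-benzylation and Knoevenagel–Doebner chain extension of an aldehyde; acidolysis and hydrogenation would end it.
Its weakest steps would be:
- the nitrile hydrogenation over Raney Ni, which would need pressure and ammonia to hold back secondary-amine by-products and would give a polar diamine that is hard to purify;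
- the carbamate installation with its later acidolysis and free-basing of a tetraamine, operations that would form no skeletal bond;
- the chain extension, which would rebuild a C6–C3 acid that can be had with all its carbons in place.

The new route would cut the C6–C7 bond in the middle of the N4–(CH2)4–N9 bridge (4,9-diazadodecane numbering), the bond crossed by the C2 axis of the acyclic chain, so the target becomes the homodimer of one half. The key step would join two identical primary carbons, each released as a radical by reductive decarboxylation of an N-acyloxyphthalimide, and would create the whole differentiated tetraamine chain in one operation. Each half would come from a symmetric C3 diamine by ester aminolysis and one aza-Michael addition to an acrylate, whose carboxyl group is a traceless handle lost as CO2. No nitrile would be reduced, no alkene built and removed, and the nitrogen protection would fall in the final hydrogenolysis.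

Key step: step 6

Remark: the target is taken as the neutral free base of the given SMILES; it has no stereocentre, and its only rings, the two benzene rings, are bought in with the arylpropanoic acid.

Step 1
Reactants: 1 3-(3,4-dihydroxyphenyl)propanoic acid (dihydrocaffeic acid); 2 benzyl bromide (3.3 equiv)
Product: 3 benzyl 3-[3,4-bis(benzyloxy)phenyl]propanoate
Conditions: K2CO3 (4 equiv), DMF, 60 °C, N2, 8 h
Reagents that add atoms: benzyl bromide 2, BrCc1ccccc1
Why: Williamson ether synthesis together with carboxylate O-alkylation, in which the two phenoxides and the carboxylate each displace bromide (SN2), so that one operation should mask the oxidation-prone catechol as hydrogenolysable ethers and turn the acid into an ester ready for aminolysis; no stereocentre is formed.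

Step 2
Reactants: 3 benzyl 3-[3,4-bis(benzyloxy)phenyl]propanoate; 4 1,3-diaminopropane (10 equiv)
Product: 5 N-(3-aminopropyl)-3-[3,4-bis(benzyloxy)phenyl]propanamide
Conditions: neat 4, 70 °C, 16 h; excess 4 distilled off, acid–base extraction
Reagents that add atoms: 1,3-diaminopropane 4, NCCCN
Why: Ester aminolysis (acyl substitution), in which the large excess of the symmetric diamine should hold the reaction at the mono-amide, while the basic product is separated from benzyl alcohol and from any neutral bis-amide by extraction into aqueous acid; aryl benzyl ethers are inert to amines.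

Step 3
Reactants: 5 N-(3-aminopropyl)-3-[3,4-bis(benzyloxy)phenyl]propanamide; 6 methyl acrylate (1.05 equiv); 7 benzyl chloroformate (1.2 equiv)
Product: 9 methyl N-[(benzyloxy)carbonyl]-N-{3-[3-(3,4-bis(benzyloxy)phenyl)propanamido]propyl}-β-alaninate, via secondary amino ester 8 (not isolated)
Conditions: 6, MeOH, 0 °C → rt, 16 h, evaporated; then 7, Na2CO3 (2 equiv), CH2Cl2–H2O, 0 °C → rt, 3 h; silica chromatography
Reagents that add atoms: methyl acrylate 6, C=CC(=O)OC; benzyl chloroformate 7, O=C(Cl)OCc1ccccc1
Why: Aza-Michael addition followed by Schotten–Baumann carbamate formation, in which the first addition of the primary amine in methanol should be much faster than a second one at the more hindered secondary amine, and the carbamate installed at once blocks retro-Michael loss and gives a neutral compound for chromatography; the secondary amide N–H does not react.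

Step 4
Reactants: 9 methyl N-[(benzyloxy)carbonyl]-N-{3-[3-(3,4-bis(benzyloxy)phenyl)propanamido]propyl}-β-alaninate; 10 lithium hydroxide monohydrate (2 equiv)
Product: 11 N-[(benzyloxy)carbonyl]-N-{3-[3-(3,4-bis(benzyloxy)phenyl)propanamido]propyl}-β-alanine
Conditions: THF–H2O 3:1, 0 °C → rt, 4 h; then 1 M HCl to pH 3, EtOAc extraction
Reagents that add atoms: lithium hydroxide monohydrate 10, O.[Li+].[OH-]
Why: Ester saponification (BAc2), which a methyl ester should undergo at rt while the benzyl carbamate, the secondary amide and the benzyl ethers are left intact.

Step 5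
Reactants: 11 N-[(benzyloxy)carbonyl]-N-{3-[3-(3,4-bis(benzyloxy)phenyl)propanamido]propyl}-β-alanine; 12 N-hydroxyphthalimide (1.1 equiv)
Product: 14 1,3-dioxoisoindolin-2-yl N-[(benzyloxy)carbonyl]-N-{3-[3-(3,4-bis(benzyloxy)phenyl)propanamido]propyl}-β-alaninate, via O-acylisourea 13 (not isolated)
Conditions: DIC (1.1 equiv), DMAP (0.05 equiv), CH2Cl2, 0 °C → rt, 3 h; urea filtered off, short silica plug
Reagents that add atoms: N-hydroxyphthalimide 12, ON1C(=O)c2ccccc2C1=O
Why: Steglich-type carbodiimide esterification, in which N-hydroxyphthalimide intercepts the O-acylisourea to give a redox-active ester that accepts one electron at a mild potential; both nitrogens of the chain are already acylated, so no other site competes.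

Step 6
Reactants: 14 1,3-dioxoisoindolin-2-yl N-[(benzyloxy)carbonyl]-N-{3-[3-(3,4-bis(benzyloxy)phenyl)propanamido]propyl}-β-alaninate (two molecules combine)
Product: 16 N4,N9-bis(benzyloxycarbonyl)-N1,N12-bis{3-[3,4-bis(benzyloxy)phenyl]propanoyl}spermine, via primary alkyl radical 15 (not isolated)
Conditions: NiCl2·6H2O (20 mol %), 2,2':6',2''-terpyridine (20 mol %), LiBr (electrolyte), DMF, Zn anode, reticulated vitreous carbon cathode, undivided cell, constant current (ca. 2.5 F/mol), rt, Ar; 1 M HCl wash, silica chromatography
Reagents that add atoms: none
Why: Nickel-catalysed electroreductive decarboxylative homocoupling, in which cathodically generated low-valent nickel passes one electron to the N-acyloxyphthalimide, the radical anion loses phthalimide anion and CO2 to give primary radical 15, and nickel then carries two such alkyl groups and joins them by C(sp3)–C(sp3) reductive elimination while the zinc anode is consumed. The closest known reaction type is the nickel-catalysed reductive doubly decarboxylative alkyl–alkyl coupling of redox-active esters, with the reductive dimerisation of alkyl halides as a second model; it is the reductive counterpart of a Kolbe electrolysis. No ring is closed and no stereocentre is formed: the step forms the C6–C7 bond, doubles the molecule and so should deliver the complete chain with its four nitrogens already differentiated. The selectivity needed is alkyl–alkyl coupling in preference to hydrogen-atom capture (the alkane) and β-hydride elimination (the enecarbamate); it should be secured by the unhindered primary radical, by the tridentate terpyridine ligand, by a high substrate concentration and by the identity of the two partners, which excludes any statistical mixture. The reductive manifold is chosen because an anodic coupling of acid 11 would oxidise the 1,2-dialkoxybenzene rings before the carboxylate, whereas aryl benzyl ethers, benzyl carbamates and secondary amides are inert to zerovalent and monovalent nickel, and the carbamate nitrogen β to the radical is too poor a leaving group to be eliminated.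

Step 7
Reactants: 16 N4,N9-bis(benzyloxycarbonyl)-N1,N12-bis{3-[3,4-bis(benzyloxy)phenyl]propanoyl}spermine
Product: 17 kukoamine A [N1,N12-bis(3,4-dihydroxyhydrocinnamoyl)spermine]
Conditions: H2 (3 bar), 20% Pd(OH)2/C, degassed THF–EtOH–H2O (4:4:1), rt, 16 h; filtered through Celite under Ar, evaporated
Reagents that add atoms: none
Why: Catalytic hydrogenolysis, which should cleave the four aryl benzyl ethers and the two benzyl carbamates (the carbamic acids lose CO2) in one operation, so that the neutral target is obtained by filtration and evaporation without a basic work-up of the free catechol; no stereocentre arises.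

**Compound list**
1 | 3-(3,4-dihydroxyphenyl)propanoic acid (dihydrocaffeic acid) | OC(=O)CCc1ccc(O)c(O)c1 | starting material
2 | benzyl bromide | BrCc1ccccc1 | starting material
3 | benzyl 3-[3,4-bis(benzyloxy)phenyl]propanoate | O=C(CCc1ccc(OCc2ccccc2)c(OCc2ccccc2)c1)OCc1ccccc1 | intermediate
4 | 1,3-diaminopropane | NCCCN | starting material
5 | N-(3-aminopropyl)-3-[3,4-bis(benzyloxy)phenyl]propanamide | NCCCNC(=O)CCc1ccc(OCc2ccccc2)c(OCc2ccccc2)c1 | intermediate
6 | methyl acrylate | C=CC(=O)OC | starting material
7 | benzyl chloroformate | O=C(Cl)OCc1ccccc1 | starting material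
8 | methyl N-{3-[3-(3,4-bis(benzyloxy)phenyl)propanamido]propyl}-β-alaninate (secondary amino ester, not isolated) | COC(=O)CCNCCCNC(=O)CCc1ccc(OCc2ccccc2)c(OCc2ccccc2)c1 | intermediate
9 | methyl N-[(benzyloxy)carbonyl]-N-{3-[3-(3,4-bis(benzyloxy)phenyl)propanamido]propyl}-β-alaninate | COC(=O)CCN(CCCNC(=O)CCc1ccc(OCc2ccccc2)c(OCc2ccccc2)c1)C(=O)OCc1ccccc1 | intermediate
10 | lithium hydroxide monohydrate | O.[Li+].[OH-] | starting material
11 | N-[(benzyloxy)carbonyl]-N-{3-[3-(3,4-bis(benzyloxy)phenyl)propanamido]propyl}-β-alanine | OC(=O)CCN(CCCNC(=O)CCc1ccc(OCc2ccccc2)c(OCc2ccccc2)c1)C(=O)OCc1ccccc1 | intermediate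
12 | N-hydroxyphthalimide | ON1C(=O)c2ccccc2C1=O | starting material
13 | O-acylisourea from 11 and DIC (not isolated) | CC(C)NC(=NC(C)C)OC(=O)CCN(CCCNC(=O)CCc1ccc(OCc2ccccc2)c(OCc2ccccc2)c1)C(=O)OCc1ccccc1 | intermediate
14 | 1,3-dioxoisoindolin-2-yl N-[(benzyloxy)carbonyl]-N-{3-[3-(3,4-bis(benzyloxy)phenyl)propanamido]propyl}-β-alaninate | O=C(CCN(CCCNC(=O)CCc1ccc(OCc2ccccc2)c(OCc2ccccc2)c1)C(=O)OCc1ccccc1)ON1C(=O)c2ccccc2C1=O | intermediate
15 | 2-{[(benzyloxy)carbonyl]{3-[3-(3,4-bis(benzyloxy)phenyl)propanamido]propyl}amino}ethyl radical (not isolated) | [CH2]CN(CCCNC(=O)CCc1ccc(OCc2ccccc2)c(OCc2ccccc2)c1)C(=O)OCc1ccccc1 | intermediate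
16 | N4,N9-bis(benzyloxycarbonyl)-N1,N12-bis{3-[3,4-bis(benzyloxy)phenyl]propanoyl}spermine | O=C(CCc1ccc(OCc2ccccc2)c(OCc2ccccc2)c1)NCCCN(C(=O)OCc1ccccc1)CCCCN(C(=O)OCc1ccccc1)CCCNC(=O)CCc1ccc(OCc2ccccc2)c(OCc2ccccc2)c1 | intermediate
17 | kukoamine A | O=C(CCc1ccc(O)c(O)c1)NCCCNCCCCNCCCNC(=O)CCc1ccc(O)c(O)c1 | target

Total step count: 7. Longest linear sequence: 7 steps (the route is linear; the two halves are joined by dimerisation in step 6).

Steps most likely to fail:

Step 6. Radical 15 may capture a hydrogen atom (hydrodecarboxylation), or the alkylnickel species may undergo β-hydride elimination before the second alkyl group arrives, so that little dimer forms. The fallback would give up the central C–C coupling and take the bridge from a commercial tetraamine. It sets out from ester 3, which would be heated with spermine (0.5 equiv, neat or in a little toluene, 90 °C). Ester aminolysis should occur only at the two primary amines, the hindered secondary amines being far slower, to give N1,N12-bis{3-[3,4-bis(benzyloxy)phenyl]propanoyl}spermine F1. Hydrogenolysis of its four benzyl ethers under the conditions of step 7 would come back to the route at 17.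

Step 3. A second conjugate addition at the secondary amine (tertiary bis-adduct) or incomplete addition may lower the amount of the mono-adduct. The fallback would enforce a single alkylation through a sulfonamide (Fukuyama amine synthesis). It sets out from amine 5, which with 2-nitrobenzenesulfonyl chloride and Et3N in CH2Cl2 would give 3-[3,4-bis(benzyloxy)phenyl]-N-{3-[(2-nitrophenyl)sulfonylamino]propyl}propanamide F2, a compound with one acidic N–H only. Aza-Michael addition of its anion to methyl acrylate (K2CO3, DMF) would give methyl N-{3-[3-(3,4-bis(benzyloxy)phenyl)propanamido]propyl}-N-[(2-nitrophenyl)sulfonyl]-β-alaninate F3. Thiophenol and K2CO3 in DMF would remove the sulfonyl group by ipso-substitution and come back to the route at 8, which is then treated with benzyl chloroformate as in step 3.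

Step 7. The liberated secondary amines may poison the palladium, the increasingly polar product may precipitate on the catalyst, and the free catechol may oxidise in air during isolation, so that partly protected material remains. The fallback would replace reduction by Lewis-acid dealkylation. It sets out from 16, which with BBr3 (excess) in CH2Cl2 at −78 → 0 °C and a methanol quench should lose all six benzyl groups and give the air-stable salt kukoamine A bis(hydrobromide) F4. Free-basing on a weakly basic ion-exchange resin under Ar would come back to the route at 17.

**Further compounds**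
F1 | step 6 | N1,N12-bis{3-[3,4-bis(benzyloxy)phenyl]propanoyl}spermine | O=C(CCc1ccc(OCc2ccccc2)c(OCc2ccccc2)c1)NCCCNCCCCNCCCNC(=O)CCc1ccc(OCc2ccccc2)c(OCc2ccccc2)c1
F2 | step 3 | 3-[3,4-bis(benzyloxy)phenyl]-N-{3-[(2-nitrophenyl)sulfonylamino]propyl}propanamide | O=C(CCc1ccc(OCc2ccccc2)c(OCc2ccccc2)c1)NCCCNS(=O)(=O)c1ccccc1[N+](=O)[O-]
F3 | step 3 | methyl N-{3-[3-(3,4-bis(benzyloxy)phenyl)propanamido]propyl}-N-[(2-nitrophenyl)sulfonyl]-β-alaninate | COC(=O)CCN(CCCNC(=O)CCc1ccc(OCc2ccccc2)c(OCc2ccccc2)c1)S(=O)(=O)c1ccccc1[N+](=O)[O-]
F4 | step 7 | kukoamine A bis(hydrobromide) | O=C(CCc1ccc(O)c(O)c1)NCCCNCCCCNCCCNC(=O)CCc1ccc(O)c(O)c1.Br.Br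
A1 | direct plan | N,N'-bis(2-cyanoethyl)butane-1,4-diamine | N#CCCNCCCCNCCC#N
A2 | direct plan | di-tert-butyl butane-1,4-diylbis[(3-aminopropyl)carbamate] (N4,N9-di-Boc-spermine) | NCCCN(C(=O)OC(C)(C)C)CCCCN(C(=O)OC(C)(C)C)CCCN
A3 | direct plan | 2,5-dioxopyrrolidin-1-yl (E)-3-[3,4-bis(benzyloxy)phenyl]acrylate | O=C(/C=C/c1ccc(OCc2ccccc2)c(OCc2ccccc2)c1)ON1C(=O)CCC1=O
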